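## Structural features

The target is a biflavanoid: an upper 7,8,3',4'-tetrahydroxyflavan-3-ol and a lower 7,8,4'-trihydroxyflavan-3,4-diol, joined by one bond from the sp3 carbon C4 of the upper unit to C6 of lower ring A. Each unit holds a contiguous triad of stereocentres: upper C2/C3/C4 are 2,3-cis and 3,4-trans (2R,3R,4S), lower C2/C3/C4 are all-cis (2R,3R,4R). The two triads are separated by lower ring A, so neither can steer the other. Lower ring A is substituted at every carbon but C5 (O1, O8, O7, upper C4 at C6, lower C4 at C4a). The fragile groups are the 2,3-cis flavan-3-ol (ring opening at O1–C2 once the 4'-phenol is free in base), the lower benzylic C4 hydroxyl para to O7 (ionised by acid, lost on over-reduction) and the catechol and pyrogallol-type rings (air oxidation). The real difficulty is upper C4, a diarylmethine that must stand trans to O3 next to a cis C2/C3 pair and that is also the junction to a crowded arene; the second difficulty is the all-cis lower triad, which has no internal control element. The key step uses the fact that upper C4 is bonded to C4a of upper ring A, ortho to O1, and is trans to O3: this is the pattern left by anti opening of a trans C3–C4 epoxide by ring A through its only free ortho carbon.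

## Logic of the disconnections

22 to 21. The five benzylic O–CH2 bonds and the two O–C bonds of the diphenylmethylene ketal are cut. Seven oxidation-prone phenols are best freed last, in one neutral operation, so that all earlier chemistry runs on ethers. The forward step must stop before the benzylic C4–O bond of the lower unit is attacked.

21 to 20. The C2–H, C3–H and C4–H bonds of lower ring C are cut, which leads back to a flat 3-hydroxy-4-pyranone. Three substituents on one face are the mark of hydrogen arriving from the other face of a planar ring, and three stereocentres vanish at once. The forward step needs the catalyst to choose the face, because the upper triad is too far away to do so.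

20 to 19. O1–C2 and C3–O of lower ring C are cut (oxidative cyclisation of a 2'-hydroxychalcone). The heterocycle becomes an open enone. The forward step needs six-membered closure, which the unsubstituted C6' position favours.

19 to 16 and 17. The enone C=C bond is cut and the ortho phenol is returned to its sulfonate. Lower ring B then comes from a commodity aldehyde. The forward step needs a base that cleaves the sulfonate and drives the condensation without harming the cis-flavan.

16 to 14. The aryl–acetyl bond is cut and bromine stands in its place. A methyl ketone would not pass the organometallic and Lewis-acid steps, while bromine is inert there and mildly electron-withdrawing. The forward step must couple at C–Br beside an aryl sulfonate and a free secondary alcohol.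

14 to 13 (key). Upper C4–C4a is cut. Ring C becomes an aryl ether side chain and the 3,4-trans relation becomes the geometry of a trans-epoxide; one ring, one C–C bond and one stereocentre are removed. The forward step needs invertive 6-endo opening, and 13 is designed for that. The oxygen para to the epoxide carbon is a tosylate and not a benzyl ether, because a 2,4-dialkoxyphenyl oxirane would ionise too easily to survive its own preparation or to open with inversion; the same group marks the future lower O1 for selective release. The ring-A catechol is a diphenylmethylene ketal, reached in one step from 1. The stereochemical bookkeeping of the pair was re-derived and is consistent: a trans-epoxide in 13, inversion at C4, and 2,3-cis-3,4-trans in 14.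

13 to 12 and 2. C2–O1 is cut. Ring A arrives as a phenol and displaces a benzylic carbinol with inversion, so the threo ether needed for 2,3-cis comes from the erythro alcohol. The forward step needs a clean SN2 course at an electron-rich benzylic carbon.

12 to 11. The two C–O bonds of the epoxide are cut. Hydroxyl-directed asymmetric epoxidation gives the erythro isomer with a reagent-defined face, so two stereocentres come from one alkene. The allylic alcohol and the product epoxide must survive the titanium alkoxide.

11 to 7 and 8. The bond between the carbinol carbon (future C2) and the alkene carbon (future C3) is cut. Two aryl building blocks of similar size result, and the E geometry comes from syn hydrometalation. The forward addition should be enantioselective, with the next step as a safety net.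

7 to 6 to 4 to 3. The alkyne carbon (one-carbon homologation of the formyl group), the O–S and O–CH2 bonds and the C–Br bond are cut. Compound 3 already carries the three adjacent oxygens, and its formyl carbon becomes upper C4. The forward steps need bromination at the one doubly activated position and sulfonylation of the most acidic phenol only.

2 to 1. The two ketal C–O bonds are cut. The symmetry of 1 means that any adjacent pair of hydroxyls gives the same product.

## Other disconnections considered

Alternative 1: The cut lies in upper ring A: the aryl–oxygen bond O1–C8a and the C8–O bond, the latter traded for C8–B. In the forward direction the open-chain fluoroarene alcohol A2, which already carries the lower unit and the whole C2/C3/C4 triad, would be treated with a hindered lithium amide. Deprotonation at C8 between fluorine and the O7 ether, loss of lithium fluoride, addition of the C2 alkoxide to C8a of the aryne and trapping of the C8 anion with a borate ester would give boronic acid A1, whose C–B bond is later oxidised to O8.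
- In favour: the ring closes under base, where neither C2 nor C4 can ionise, so the triad is only carried and never put at risk. On stereochemical safety at the ring-closing event this plan is the better one. Its regiochemistry (six-membered ring, anion next to O7) is as unambiguous as in the chosen plan.
- Against: the diarylmethine C4 must be made in an acyclic setting by some other stereoselective C–C bond formation, which is the problem the epoxide closure solves in passing. The strong base meets a doubly benzylic C4–H with a β-alkoxy group (loss of O3 by elimination) and seven benzylic ether methylenes. The fluorinated ring-A piece is not a commodity. The step sits at the end of a long linear sequence with the whole lower unit on board.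
- Step economy: longer (extra oxidation at C8, an extra group on O3, separate construction of C4).

Alternative 2: The cut goes through lower ring A at C5–C6 and C4a–C8a. The 1-methoxy-1,3-bis(silyloxy)-2-benzyloxy diene A4, attached to upper C4, would add to the ynone A5; loss of methanol and of the silyl groups aromatises the adduct to acetophenone A3.
- In favour: A3 is the chelated 2'-hydroxyacetophenone itself, so the bromine–acetyl exchange and the unmasking of the ortho phenol (step 9 and the first half of step 10) are not needed. On arrival at the chalcone precursor this plan is the better one. The polarity of diene and ynone fixes the regiochemistry. Upper C4 would be set earlier by addition of a carbon nucleophile to a cyclic flavan-4-yl cation trans to O3, which is at least the equal of the epoxide opening in reliability.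
- Against: a benzene ring that the chosen plan buys with all three oxygens in place is built atom by atom. The ketene-acetal diene is hydrolytically fragile and must be made by double enolisation on a chiral intermediate whose C4–H is β to O3. Its substituted terminus, on a secondary carbon, slows the cycloaddition.
- Step economy: longer; the two steps saved after the key step are outweighed by the synthesis of A4.

Alternative 3: The cut removes lower ring C: O1–C2, C3–C4 and the C4–O bond. Salicylaldehyde A7, benzyl alcohol A9 and the Z-styrylboronate A8 would combine under a chiral Brønsted acid. Hemiacetal formation and loss of water give a 4-benzyloxy ortho-quinone methide, which adds A8 in an inverse-demand hetero-cycloaddition to the all-cis boronate A6; oxidation of C–B with retention then gives O3.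
- In favour: three bonds and all three lower stereocentres come from one catalyst-controlled step. On this count it is better than the chosen plan, whose lower triad rests on the single step that goes beyond precedent. It is also not a rival of the chosen key step but a possible continuation of it, since A7 could be reached from 14 by exchanging bromine for a formyl group.
- Against: an alkenylboronate is a weak 2π partner for a quinone methide. The Z geometry must survive the acid. The all-cis outcome needs both endo selectivity and catalyst control over a large chiral aldehyde. The same acid could ionise the benzylic C2–O1 bond of the upper unit. The C4 benzyl ether must later be cut at O–CH2 and not at C4–O.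
- Step economy: about equal (formylation, cycloaddition, oxidation against steps 9 to 12).

Key step: step 8

Assumption: the ligand antipodes in steps 5 and 12 are assigned by analogy and would be confirmed on model substrates; the tartrate in step 6 follows the established rule that the fast-reacting enantiomer of an E secondary allylic alcohol gives the erythro epoxy alcohol.
Remark: upper C4 keeps one geometry from 14 to 22; its CIP label is R in 14–21 and S in 22 only because the ranking of its two aryl groups changes on deprotection.

## Route

Step 1
Reactants: 1 pyrogallol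
Product: 2 2,2-diphenyl-1,3-benzodioxol-4-ol
Conditions: Ph2CCl2, neat, 170 °C
Reagents that add atoms: dichlorodiphenylmethane ClC(Cl)(c1ccccc1)c1ccccc1
Why: Ketalisation of a catechol pair by a gem-dichloride; 1 is symmetric, so either adjacent pair gives the same benzodioxole and one phenol stays free as the later O1. The ketal masks O7 and O8 of upper ring A and leaves in the final hydrogenolysis.

Step 2
Reactants: 3 2,3,4-trihydroxybenzaldehyde
Product: 4 5-bromo-2,3,4-trihydroxybenzaldehyde
Conditions: Br2 (1.0 equiv), AcOH, rt
Reagents that add atoms: bromine BrBr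
Why: Electrophilic aromatic bromination; C5 is the only position activated by two hydroxyls (ortho to O4, para to O2) and it is meta to the formyl group. The bromine is the placeholder for the lower C4a acetyl group.

Step 3
Reactants: 4 5-bromo-2,3,4-trihydroxybenzaldehyde
Product: 6 2,3-bis(benzyloxy)-5-bromo-4-(tosyloxy)benzaldehyde, via monotosylate 5 (not isolated)
Conditions: TsCl (1.0 equiv), K2CO3 (1.05 equiv), DMF, 0 °C; then BnBr, K2CO3, 50 °C
Reagents that add atoms: p-toluenesulfonyl chloride Cc1ccc(cc1)S(Cl)(=O)=O; benzyl bromide BrCc1ccccc1
Why: Regioselective sulfonylation followed by Williamson benzylation: with one equivalent of base the phenoxide para to the formyl group (the most acidic one) forms and is sulfonylated, then the two remaining phenols are benzylated. The tosylate marks the future lower O1 and removes the donor para to the future epoxide carbon.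

Step 4
Reactants: 6 2,3-bis(benzyloxy)-5-bromo-4-(tosyloxy)benzaldehyde
Product: 7 2,3-bis(benzyloxy)-6-bromo-4-ethynylphenyl 4-methylbenzenesulfonate
Conditions: TMSCHN2, LiN(iPr)2, THF, −78 °C → rt
Reagents that add atoms: (trimethylsilyl)diazomethane C[Si](C)(C)C=[N+]=[N-]
Why: Colvin rearrangement: lithiated trimethylsilyldiazomethane adds to the aldehyde, loss of silanolate and N2 gives an alkylidene carbene, and a 1,2-hydride shift gives the terminal alkyne. No butyllithium and no alkaline methanol are present, so the aryl bromide and the tosylate should survive.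

Step 5
Reactants: 7 2,3-bis(benzyloxy)-6-bromo-4-ethynylphenyl 4-methylbenzenesulfonate; 8 3,4-bis(benzyloxy)benzaldehyde
Product: 11 (R,E)-1-[3,4-bis(benzyloxy)phenyl]-3-[2,3-bis(benzyloxy)-5-bromo-4-(tosyloxy)phenyl]prop-2-en-1-ol, via alkenylborane 9 (not isolated), via alkenylzinc 10 (not isolated)
Conditions: Cy2BH, toluene, 0 °C → rt; Me2Zn, −78 °C; (+)-MIB [(2R)-3-exo-morpholinoisoborneol] (5 mol%), then 8, −10 °C
Reagents that add atoms: none
Why: syn Hydroboration gives the E-alkenylborane, boron-to-zinc exchange gives the alkenylzinc, and the amino-alcohol-catalysed addition to the aryl aldehyde (catalytic asymmetric alkenylzinc addition) forms the C2–C3 bond. The carbinol centre is set by the ligand, (+)-MIB being chosen to give the R alcohol; step 6 reacts fast only with that enantiomer and so corrects a shortfall.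

Step 6
Reactants: 11 (R,E)-1-[3,4-bis(benzyloxy)phenyl]-3-[2,3-bis(benzyloxy)-5-bromo-4-(tosyloxy)phenyl]prop-2-en-1-ol
Product: 12 (S)-[3,4-bis(benzyloxy)phenyl]{(2S,3S)-3-[2,3-bis(benzyloxy)-5-bromo-4-(tosyloxy)phenyl]oxiran-2-yl}methanol (erythro epoxy alcohol)
Conditions: Ti(OiPr)4 (10 mol%), L-(+)-DIPT (15 mol%), t-BuOOH (1.1 equiv), 4 Å MS, CH2Cl2, −20 °C
Reagents that add atoms: tert-butyl hydroperoxide CC(C)(C)OO
Why: Sharpless asymmetric epoxidation in its kinetic-resolution sense: with L-(+)-tartrate the R carbinol is the fast-reacting enantiomer and oxygen arrives on the face that gives the erythro epoxy alcohol, which fixes both epoxide carbons as in (2S,3S)-3-arylglycidols. Residual S alcohol is left behind, which raises the enantiomeric purity.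

Step 7
Reactants: 12 erythro epoxy alcohol (as in step 6); 2 2,2-diphenyl-1,3-benzodioxol-4-ol
Product: 13 aryloxy trans-epoxide: 4-{(R)-[3,4-bis(benzyloxy)phenyl][(2R,3S)-3-(2,3-bis(benzyloxy)-5-bromo-4-(tosyloxy)phenyl)oxiran-2-yl]methoxy}-2,2-diphenyl-1,3-benzodioxole
Conditions: PPh3, DIAD, toluene, 0 °C → rt
Reagents that add atoms: none
Why: Mitsunobu etherification: the phenol displaces the oxyphosphonium group with inversion at the benzylic carbinol, turning the erythro epoxy alcohol into the threo aryl ether that maps onto 2,3-cis. The β-epoxide oxygen disfavours ionisation, as in Mitsunobu inversions of α-oxygenated 3,4-dialkoxyphenyl carbinols.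

Step 8
Reactants: 13 aryloxy trans-epoxide (as in step 7)
Product: 14 4-(bromoaryl)flavan-3-ol: (2R,3R)-2-[3,4-bis(benzyloxy)phenyl]-4-[2,3-bis(benzyloxy)-5-bromo-4-(tosyloxy)phenyl]-7,8-(diphenylmethylenedioxy)chroman-3-ol, 4-aryl trans to 3-OH
Conditions: HFIP/CH2Cl2 (1:1), 0 °C → rt
Reagents that add atoms: none
Why: HFIP hydrogen-bonds to the epoxide oxygen and polarises the benzylic C4–O bond; ring A, whose only free carbon ortho to O1 is also para to the O7 ketal oxygen, attacks C4 from the side opposite the departing oxygen, and rearomatisation gives the chroman (BF3·OEt2 at −78 °C is the stronger activation if HFIP alone is too slow). The closest known reaction type is the intramolecular Friedel–Crafts epoxy-arene cyclisation of 3-aryl glycidyl aryl ethers to trans-4-arylchroman-3-ols. Upper ring C closes in the 6-endo-tet mode at the epoxide, with C4 attacked and O3 left outside the new ring; the five-membered alternative through C3 has no benzylic assistance and is retarded by the adjacent C2–O bond, and attack on C4 by ring B would need a strained 5-endo closure. The single new stereocentre, C4, is fixed by inversion of the trans-epoxide carbon, which puts the pendant aryl trans to the freed 3-hydroxyl while C2 and C3 are untouched. The step needs an invertive and not a cationic opening: the tosylate para to C4 and the bromine take away the strongest donor of the pendant ring, so that C4 is activated but not freely ionised, and C2 is kept from ionising by its β-oxygen. Site selectivity on ring A is structural, since C4a is the only ortho position open.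

Step 9
Reactants: 14 4-(bromoaryl)flavan-3-ol (as in step 8)
Product: 16 4-(acetylaryl)flavan-3-ol: compound 14 with acetyl in place of bromine, via enol ether 15 (not isolated)
Conditions: tributyl(1-ethoxyvinyl)stannane, Pd(PPh3)4 (5 mol%), toluene, 100 °C; then 1 M HCl, THF, 0 °C
Reagents that add atoms: tributyl(1-ethoxyvinyl)stannane CCCC[Sn](CCCC)(CCCC)C(=C)OCC; water O
Why: Stille coupling at the C–Br bond (the aryl tosylate is inert with triphenylphosphine ligands) with an acetyl-anion equivalent, then mild acid hydrolysis of the enol ether. No organolithium is used, so the free 3-hydroxyl and the tosylate need no protection.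

Step 10
Reactants: 16 4-(acetylaryl)flavan-3-ol (as in step 9); 17 4-(benzyloxy)benzaldehyde
Product: 19 2'-hydroxychalcone: (E)-enone from the acetyl group of the detosylated 16 and aldehyde 17, via hydroxyacetophenone 18 (not isolated)
Conditions: KOH, EtOH/THF, 60 °C; then 17, 40 °C
Reagents that add atoms: none
Why: Hydroxide cleaves the aryl sulfonate at sulfur to the chelated phenoxide, and Claisen–Schmidt condensation of the methyl ketone with the aldehyde gives the E-chalcone. Benzyl ethers, the ketal and the 2,3-cis flavan (no free 4'-phenol) are stable to base.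

Step 11
Reactants: 19 2'-hydroxychalcone (as in step 10)
Product: 20 flavonol: 7,8-bis(benzyloxy)-2-[4-(benzyloxy)phenyl]-3-hydroxy-4H-chromen-4-one carrying the protected upper unit at C6
Conditions: 30% H2O2, NaOH, MeOH/THF, 0 °C → rt
Reagents that add atoms: hydrogen peroxide OO
Why: Algar–Flynn–Oyamada oxidation: alkaline peroxide converts the 2'-hydroxychalcone into the 3-hydroxyflavone, forming O1–C2 and C3–O of lower ring C. With C6' unsubstituted the six-membered closure is expected and not the aurone.

Step 12
Reactants: 20 flavonol (as in step 11)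
Product: 21 protected target: lower unit (2R,3R,4R)-all-cis-flavan-3,4-diol, five benzyl ethers and the ketal retained
Conditions: H2 (100 bar), Ru(cod)(2-methylallyl)2 (5 mol%), (R,R)-SINpEt·HBF4 (10 mol%), KOtBu (15 mol%), toluene, 40 °C
Reagents that add atoms: none
Why: Proposed new method: the closest known reaction type is the homogeneous hydrogenation of flavones and chromones to cis-flavan-4-ols with chiral ruthenium–NHC catalysts, and its extension to a 3-hydroxyflavone with a tetrasubstituted enol double bond is untested; syn addition of H2 to C2=C3 on the catalyst-chosen face should set the 2-aryl and 3-hydroxyl cis, and reduction of the C4 ketone from the same exposed face should set the 4-hydroxyl cis to both, with the 3-OH able to bind ruthenium; the face must come from the ligand (antipode chosen on a model flavonol) because the upper stereocentres are remote.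

Step 13
Reactants: 21 protected target (as in step 12)
Product: 22 target CNP0174688.1
Conditions: H2 (1 atm), Pd(OH)2/C, THF/MeOH, rt
Reagents that add atoms: none
Why: Hydrogenolysis of the five benzyl ethers and of the diphenylmethylene ketal in one operation. A neutral medium and stopping at the theoretical uptake are meant to spare the lower benzylic C4–OH.

## Compound list

1 | pyrogallol | Oc1cccc(O)c1O | starting material
2 | 2,2-diphenyl-1,3-benzodioxol-4-ol | Oc1cccc2OC(c3ccccc3)(c3ccccc3)Oc12 | intermediate
3 | 2,3,4-trihydroxybenzaldehyde | O=Cc1ccc(O)c(O)c1O | starting material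
4 | 5-bromo-2,3,4-trihydroxybenzaldehyde | O=Cc1cc(Br)c(O)c(O)c1O | intermediate
5 | 5-bromo-2,3-dihydroxy-4-(tosyloxy)benzaldehyde | O=Cc1cc(Br)c(OS(=O)(=O)c2ccc(C)cc2)c(O)c1O | intermediate (not isolated)
6 | 2,3-bis(benzyloxy)-5-bromo-4-(tosyloxy)benzaldehyde | O=Cc1cc(Br)c(OS(=O)(=O)c2ccc(C)cc2)c(OCc2ccccc2)c1OCc3ccccc3 | intermediate
7 | 2,3-bis(benzyloxy)-6-bromo-4-ethynylphenyl 4-methylbenzenesulfonate | C#Cc1cc(Br)c(OS(=O)(=O)c2ccc(C)cc2)c(OCc2ccccc2)c1OCc3ccccc3 | intermediate
8 | 3,4-bis(benzyloxy)benzaldehyde | O=Cc1ccc(OCc2ccccc2)c(OCc2ccccc2)c1 | starting material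
9 | (E)-alkenyl(dicyclohexyl)borane from 7 | C1CCCCC1B(/C=C/c2cc(Br)c(OS(=O)(=O)c3ccc(C)cc3)c(OCc3ccccc3)c2OCc3ccccc3)C1CCCCC1 | intermediate (not isolated)
10 | (E)-alkenyl(methyl)zinc from 9 | C[Zn]/C=C/c1cc(Br)c(OS(=O)(=O)c2ccc(C)cc2)c(OCc2ccccc2)c1OCc3ccccc3 | intermediate (not isolated)
11 | (R,E)-1-[3,4-bis(benzyloxy)phenyl]-3-[2,3-bis(benzyloxy)-5-bromo-4-(tosyloxy)phenyl]prop-2-en-1-ol | O[C@H](/C=C/c1cc(Br)c(OS(=O)(=O)c2ccc(C)cc2)c(OCc2ccccc2)c1OCc3ccccc3)c1ccc(OCc2ccccc2)c(OCc2ccccc2)c1 | intermediate
12 | (S)-[3,4-bis(benzyloxy)phenyl]{(2S,3S)-3-[2,3-bis(benzyloxy)-5-bromo-4-(tosyloxy)phenyl]oxiran-2-yl}methanol | c1ccccc1COc2c(OCc3ccccc3)c(OS(=O)(=O)c3ccc(C)cc3)c(Br)cc2[C@@H]2O[C@H]2[C@@H](O)c2ccc(OCc3ccccc3)c(OCc3ccccc3)c2 | intermediate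
13 | 4-{(R)-[3,4-bis(benzyloxy)phenyl][(2R,3S)-3-(2,3-bis(benzyloxy)-5-bromo-4-(tosyloxy)phenyl)oxiran-2-yl]methoxy}-2,2-diphenyl-1,3-benzodioxole | c1ccccc1COc2c(OCc3ccccc3)c(OS(=O)(=O)c3ccc(C)cc3)c(Br)cc2[C@@H]2O[C@H]2[C@H](Oc2cccc3OC(c4ccccc4)(c4ccccc4)Oc23)c2ccc(OCc3ccccc3)c(OCc3ccccc3)c2 | intermediate (key-step precursor)
14 | (2R,3R)-2-[3,4-bis(benzyloxy)phenyl]-4-[2,3-bis(benzyloxy)-5-bromo-4-(tosyloxy)phenyl]-7,8-(diphenylmethylenedioxy)chroman-3-ol, 4-aryl trans to 3-OH | c1ccccc1COc2c(OCc3ccccc3)c(OS(=O)(=O)c3ccc(C)cc3)c(Br)cc2[C@H]2c3ccc4OC(c5ccccc5)(c5ccccc5)Oc4c3O[C@H](c3ccc(OCc4ccccc4)c(OCc4ccccc4)c3)[C@@H]2O | intermediate (key-step product)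
15 | compound 14 with 1-ethoxyvinyl in place of bromine | c1ccccc1COc2c(OCc3ccccc3)c(OS(=O)(=O)c3ccc(C)cc3)c(C(=C)OCC)cc2[C@H]2c3ccc4OC(c5ccccc5)(c5ccccc5)Oc4c3O[C@H](c3ccc(OCc4ccccc4)c(OCc4ccccc4)c3)[C@@H]2O | intermediate (not isolated)
16 | compound 14 with acetyl in place of bromine | c1ccccc1COc2c(OCc3ccccc3)c(OS(=O)(=O)c3ccc(C)cc3)c(C(C)=O)cc2[C@H]2c3ccc4OC(c5ccccc5)(c5ccccc5)Oc4c3O[C@H](c3ccc(OCc4ccccc4)c(OCc4ccccc4)c3)[C@@H]2O | intermediate
17 | 4-(benzyloxy)benzaldehyde | O=Cc1ccc(OCc2ccccc2)cc1 | starting material
18 | compound 16 with free phenol in place of the tosylate (2'-hydroxyacetophenone) | c1ccccc1COc2c(OCc3ccccc3)c(O)c(C(C)=O)cc2[C@H]2c3ccc4OC(c5ccccc5)(c5ccccc5)Oc4c3O[C@H](c3ccc(OCc4ccccc4)c(OCc4ccccc4)c3)[C@@H]2O | intermediate (not isolated)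
19 | (E)-2'-hydroxychalcone from 18 and 17 | c1ccccc1COc2c(OCc3ccccc3)c(O)c(C(=O)/C=C/c3ccc(OCc4ccccc4)cc3)cc2[C@H]2c3ccc4OC(c5ccccc5)(c5ccccc5)Oc4c3O[C@H](c3ccc(OCc4ccccc4)c(OCc4ccccc4)c3)[C@@H]2O | intermediate
20 | 7,8-bis(benzyloxy)-2-[4-(benzyloxy)phenyl]-3-hydroxy-4H-chromen-4-one bearing the protected upper flavan-3-ol at C6 | O=c1c(O)c(-c2ccc(OCc3ccccc3)cc2)oc2c(OCc3ccccc3)c(OCc3ccccc3)c(cc12)[C@H]1c2ccc3OC(c4ccccc4)(c4ccccc4)Oc3c2O[C@H](c2ccc(OCc3ccccc3)c(OCc3ccccc3)c2)[C@@H]1O | intermediate
21 | protected target, lower unit (2R,3R,4R)-all-cis-flavan-3,4-diol | c1ccccc1COc1ccc(cc1)[C@H]1Oc2c(cc([C@H]3c4ccc5OC(c6ccccc6)(c6ccccc6)Oc5c4O[C@H](c4ccc(OCc5ccccc5)c(OCc5ccccc5)c4)[C@@H]3O)c(OCc3ccccc3)c2OCc2ccccc2)[C@@H](O)[C@H]1O | intermediate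
22 | CNP0174688.1, upper (2R,3R,4S), lower (2R,3R,4R) | Oc1ccc([C@H]2Oc3c(cc([C@H]4c5ccc(O)c(O)c5O[C@H](c5ccc(O)c(O)c5)[C@@H]4O)c(O)c3O)[C@@H](O)[C@H]2O)cc1 | target

## Step count and least certain steps

Total step count: 13. Longest linear sequence: 12 steps (3 to 22, steps 2 to 13); step 1 is the side branch.

Step 12 (Proposed new method). The likely failure is poor facial selectivity or stalled turnover: the catalyst class has been used on 3-unsubstituted chromones, the enol double bond here is tetrasubstituted, no stereocentre lies near it, and the free enol hydroxyl may bind ruthenium. The fallback uses known chemistry and sets out from 20. Heterogeneous hydrogenation over Raney Ni (H2, EtOH/THF) is the classical way from flavonols to 2,3-cis-3,4-cis-flavan-3,4-diols by delivery of hydrogen to one face. It has no preference between the two faces here, so it should give 21 together with its lower-unit (2S,3S,4S) diastereomer F1 in roughly equal amounts. The two differ only in the lower triad while the upper unit is constant, so they are diastereomers and are separated by chromatography. The fallback comes back to the route at 21.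

Step 8 (key step). The likely failure is ionisation of C4 before the C–C bond forms, which would erode the invertive course (some 3,4-cis isomer) or open a hydride shift to a ketone. The fallback sets out from 13. Acetolysis of the epoxide (AcOH) and acetylation (Ac2O, DMAP) give the 3,4-diacetate F2, whose C4 epimers need not be separated. TMSOTf in CH2Cl2 at −40 °C ionises the benzylic C4 acetate with participation of the C3 acetate; the trans-disubstituted 1,3-dioxolan-2-ylium ion is then opened at C4 from the rear by ring A, so both epimers should converge on the 3,4-trans 3-O-acetate F3. K2CO3 in MeOH removes the acetate, and the fallback comes back at 14. This replaces a stereospecific opening by a stereoconvergent substitution under neighbouring-group control, a known reaction type.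

Step 6. The likely failure is titanium-induced ionisation of the doubly activated 1,3-diarylallyl alcohol (transposition, racemisation) or Lewis-acid opening of the new benzylic epoxide by alkoxide. The fallback sets out from 11 and uses Shi epoxidation with the enantiomer of the fructose-derived ketone (KHSO5 as 2KHSO5·KHSO4·K2SO4, K2CO3 buffer, MeCN/dimethoxymethane/H2O, 0 °C). The face is chosen by the dioxirane and the medium is basic and free of Lewis acid. It gives 12 directly, so it comes back at 12 and makes no new compound.

Step 7. The likely failure is partial ionisation of the p-alkoxybenzylic oxyphosphonium intermediate, which would erode the inversion (erythro ether as contaminant) or lead to elimination. The fallback avoids a benzylic leaving group altogether and sets out from 8, 2 and 6.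
- Wittig reaction of 8 with Ph3P=CHCO2Et gives ethyl (E)-3-[3,4-bis(benzyloxy)phenyl]acrylate F4.
- iBu2AlH gives (E)-3-[3,4-bis(benzyloxy)phenyl]prop-2-en-1-ol F5, and ClCO2Me with pyridine gives its methyl carbonate F6.
- [Ir(cod)Cl]2 with a chiral phosphoramidite and the sodium salt of 2 gives the branched (S)-allyl aryl ether F7 by asymmetric allylic etherification; F7 has the C2 geometry of 13.
- Wittig methylenation of 6 (Ph3P=CH2) gives 2,3-bis(benzyloxy)-6-bromo-4-vinylphenyl 4-methylbenzenesulfonate F8.
- Cross-metathesis of F7 with F8 (second-generation Hoveyda–Grubbs catalyst) gives the E-alkene ether F9.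
- Shi epoxidation of F9 with the enantiomeric ketone gives the trans-epoxide, and the fallback comes back at 13.

Step 13. The likely failure is hydrogenolysis of the lower benzylic C4–OH, which is activated by O1 and O7, especially if slow ketal cleavage forces long reaction times. The fallback reverses the order of the last two operations and sets out from 20. Hydrogenolysis (H2, Pd/C, THF/MeOH) at the flavonol stage, where no benzylic carbinol exists, gives the free heptahydroxy flavonol–flavan F10. F10 is then reduced last under the conditions of step 12 in THF/MeOH; a homogeneous ruthenium hydride catalyst does not cleave benzylic C–O bonds. The fallback comes back at 22 and carries the uncertainty of step 12 with it.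

## Further compounds

F1 | step 12 | lower-unit (2S,3S,4S) diastereomer of 21 | c1ccccc1COc1ccc(cc1)[C@@H]1Oc2c(cc([C@H]3c4ccc5OC(c6ccccc6)(c6ccccc6)Oc5c4O[C@H](c4ccc(OCc5ccccc5)c(OCc5ccccc5)c4)[C@@H]3O)c(OCc3ccccc3)c2OCc2ccccc2)[C@H](O)[C@@H]1O
F2 | step 8 | 3,4-diacetate from acetolysis and acetylation of 13 (C4 epimers) | c1ccccc1COc2c(OCc3ccccc3)c(OS(=O)(=O)c3ccc(C)cc3)c(Br)cc2C(OC(C)=O)[C@@H](OC(C)=O)[C@H](Oc2cccc3OC(c4ccccc4)(c4ccccc4)Oc23)c2ccc(OCc3ccccc3)c(OCc3ccccc3)c2
F3 | step 8 | 3-O-acetate of 14 | c1ccccc1COc2c(OCc3ccccc3)c(OS(=O)(=O)c3ccc(C)cc3)c(Br)cc2[C@H]2c3ccc4OC(c5ccccc5)(c5ccccc5)Oc4c3O[C@H](c3ccc(OCc4ccccc4)c(OCc4ccccc4)c3)[C@@H]2OC(C)=O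
F0 | step 6 | none | none
F4 | step 7 | ethyl (E)-3-[3,4-bis(benzyloxy)phenyl]acrylate | CCOC(=O)/C=C/c1ccc(OCc2ccccc2)c(OCc2ccccc2)c1
F5 | step 7 | (E)-3-[3,4-bis(benzyloxy)phenyl]prop-2-en-1-ol | OC/C=C/c1ccc(OCc2ccccc2)c(OCc2ccccc2)c1
F6 | step 7 | (E)-3-[3,4-bis(benzyloxy)phenyl]allyl methyl carbonate | COC(=O)OC/C=C/c1ccc(OCc2ccccc2)c(OCc2ccccc2)c1
F7 | step 7 | (S)-4-{1-[3,4-bis(benzyloxy)phenyl]allyloxy}-2,2-diphenyl-1,3-benzodioxole | C=C[C@H](Oc1cccc2OC(c3ccccc3)(c3ccccc3)Oc12)c1ccc(OCc2ccccc2)c(OCc2ccccc2)c1
F8 | step 7 | 2,3-bis(benzyloxy)-6-bromo-4-vinylphenyl 4-methylbenzenesulfonate | C=Cc1cc(Br)c(OS(=O)(=O)c2ccc(C)cc2)c(OCc2ccccc2)c1OCc3ccccc3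
F9 | step 7 | (S,E)-alkene ether, compound 13 with C3=C4 alkene in place of the epoxide | c1ccccc1COc2c(OCc3ccccc3)c(OS(=O)(=O)c3ccc(C)cc3)c(Br)cc2/C=C/[C@H](Oc2cccc3OC(c4ccccc4)(c4ccccc4)Oc23)c2ccc(OCc3ccccc3)c(OCc3ccccc3)c2
F10 | step 13 | fully deprotected flavonol corresponding to 20 | O=c1c(O)c(-c2ccc(O)cc2)oc2c(O)c(O)c(cc12)[C@H]1c2ccc(O)c(O)c2O[C@H](c2ccc(O)c(O)c2)[C@@H]1O
A1 | alternative 1 | protected biflavanoid 8-boronic acid | O(Cc9ccccc9)c1ccc([C@H]2Oc3c(cc([C@H]4c5ccc(OCc9ccccc9)c(B(O)O)c5O[C@H](c5ccc(OCc9ccccc9)c(OCc9ccccc9)c5)[C@@H]4OCc9ccccc9)c(OCc9ccccc9)c3OCc9ccccc9)[C@H]6OC(C)(C)O[C@H]62)cc1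
A2 | alternative 1 | open-chain fluoroarene alcohol, precursor of A1 | O(Cc9ccccc9)c1ccc([C@H]2Oc3c(cc([C@@H](c5ccc(OCc9ccccc9)cc5F)[C@@H](OCc9ccccc9)[C@H](O)c5ccc(OCc9ccccc9)c(OCc9ccccc9)c5)c(OCc9ccccc9)c3OCc9ccccc9)[C@H]6OC(C)(C)O[C@H]62)cc1
A3 | alternative 2 | upper-unit 2,4-dihydroxy-3-benzyloxyacetophenone | CC(=O)c3cc([C@H]4c5ccc(OCc9ccccc9)c(OCc9ccccc9)c5O[C@H](c5ccc(OCc9ccccc9)c(OCc9ccccc9)c5)[C@@H]4OCc9ccccc9)c(O)c(OCc9ccccc9)c3O
A4 | alternative 2 | 1-methoxy-1,3-bis(trimethylsilyloxy)-2-benzyloxy diene on upper C4 | COC(O[Si](C)(C)C)=C(OCc9ccccc9)C(O[Si](C)(C)C)=C[C@H]4c5ccc(OCc9ccccc9)c(OCc9ccccc9)c5O[C@H](c5ccc(OCc9ccccc9)c(OCc9ccccc9)c5)[C@@H]4OCc9ccccc9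
A5 | alternative 2 | 3-butyn-2-one | CC(=O)C#C
A6 | alternative 3 | all-cis 4-benzyloxy-3-boryl lower unit joined to the upper unit | O(Cc9ccccc9)c1ccc([C@H]2Oc3c(cc([C@H]4c5ccc(OCc9ccccc9)c(OCc9ccccc9)c5O[C@H](c5ccc(OCc9ccccc9)c(OCc9ccccc9)c5)[C@@H]4OCc9ccccc9)c(OCc9ccccc9)c3OCc9ccccc9)[C@@H](OCc9ccccc9)[C@H]2B7OC(C)(C)C(C)(C)O7)cc1
A7 | alternative 3 | upper-unit salicylaldehyde | O=Cc3cc([C@H]4c5ccc(OCc9ccccc9)c(OCc9ccccc9)c5O[C@H](c5ccc(OCc9ccccc9)c(OCc9ccccc9)c5)[C@@H]4OCc9ccccc9)c(OCc9ccccc9)c(OCc9ccccc9)c3O
A8 | alternative 3 | (Z)-2-[2-(4-benzyloxyphenyl)ethenyl]-4,4,5,5-tetramethyl-1,3,2-dioxaborolane | CC1(C)OB(/C=C\c2ccc(OCc3ccccc3)cc2)OC1(C)C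
A9 | alternative 3 | benzyl alcohol | OCc1ccccc1
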